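**Retrosynthetic overview**

1. The target is traced back, by removal of eight benzyl ethers and one 7‑O‑silyl ether, to a 3,5‑bis(tri‑O‑benzylgalloyl) ester; both esters come from one acylation of a 3,5‑diol whose 7‑oxygen stays silylated.
2. Key disconnection: the C4–C4a bond of the pyran (C) ring. The feature used is the C4 methylene that joins the phloroglucinol carbon C4a (ortho to O1 and O5, para to O7) to the oxygen‑bearing C3, which is the imprint of a terminal oxirane opened at its CH2 by an arene.
3. The oxirane aryl ether (C2–O1 bond) comes from Mitsunobu inversion of an erythro epoxy alcohol with a phloroglucinol carrying MOM (future O5) and TIPS (future O7).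
4. Both stereocentres come from one Sharpless kinetic resolution of the racemic 1‑arylallyl alcohol made from 3,4‑bis(benzyloxy)benzaldehyde and a vinyl Grignard reagent.
5. Ring order: the A, B and galloyl rings are bought; the oxirane is made in step 2 and is turned into the pyran C ring, the only ring of the target that is built, in step 6.

Key step: step 6

**Route**

Step 1
Reactants: 1 3,4-bis(benzyloxy)benzaldehyde
Product: 2 (±)-1-[3,4-bis(benzyloxy)phenyl]prop-2-en-1-ol
Conditions: CH2=CHMgBr (1.2 equiv), THF, 0 °C; then H2O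
Reagents that add atoms: vinylmagnesium bromide, C=C[Mg]Br
Why: Grignard 1,2-addition to the aromatic aldehyde should give the racemic secondary allylic alcohol; no stereocontrol is needed because the next step resolves it.

Step 2
Reactants: 2 (±)-1-[3,4-bis(benzyloxy)phenyl]prop-2-en-1-ol
Product: 3 (S)-[3,4-bis(benzyloxy)phenyl][(2R)-oxiran-2-yl]methanol (erythro epoxy alcohol)
Conditions: Ti(OiPr)4 (15 mol %), L-(+)-DIPT (18 mol %), t-BuOOH (0.6 equiv), 4 Å MS, CH2Cl2, −20 °C
Reagents that add atoms: tert-butyl hydroperoxide, CC(C)(C)OO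
Why: Sharpless kinetic resolution of a secondary allylic alcohol: with L-(+)-DIPT the (R)-carbinol should be epoxidised much faster than the (S)-carbinol, with oxygen delivered erythro to the carbinol, which sets the (R)-oxirane carbon (future C3) and selects the carbinol that is named (S) in 3 only because the CIP priorities change.

Step 3
Reactants: 4 phloroglucinol (benzene-1,3,5-triol)
Product: 5 5-(triisopropylsilyloxy)benzene-1,3-diol
Conditions: TIPSCl (1.0 equiv), imidazole, DMF, 0 °C → rt
Reagents that add atoms: triisopropylsilyl chloride, CC(C)[Si](Cl)(C(C)C)C(C)C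
Why: Imidazole-promoted O-silylation of a phenol; the three hydroxyls are equivalent, so a limiting amount of silyl chloride should give the mono-ether as the main component of a statistical mixture that is separable by chromatography.

Step 4
Reactants: 5 5-(triisopropylsilyloxy)benzene-1,3-diol
Product: 6 3-(methoxymethoxy)-5-(triisopropylsilyloxy)phenol
Conditions: MOMCl (1.0 equiv), i-Pr2NEt, CH2Cl2, 0 °C → rt
Reagents that add atoms: chloromethyl methyl ether, COCCl
Why: MOM protection of a phenol with a hindered amine base; the two hydroxyls are equivalent, so one equivalent should give mainly the mono-acetal, separable from bis-acetal and recovered diol.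

Step 5
Reactants: 3 (S)-[3,4-bis(benzyloxy)phenyl][(2R)-oxiran-2-yl]methanol; 6 3-(methoxymethoxy)-5-(triisopropylsilyloxy)phenol (1.3 equiv)
Product: 7 (2R)-2-{(R)-[3,4-bis(benzyloxy)phenyl][3-(methoxymethoxy)-5-(triisopropylsilyloxy)phenoxy]methyl}oxirane (threo aryl ether)
Conditions: PPh3, DIAD, toluene, 0 °C → rt
Reagents that add atoms: none
Why: Mitsunobu etherification: the phenoxide should displace the oxyphosphonium of the secondary benzylic alcohol with inversion (S → R at the future C2), the adjacent oxirane oxygen disfavours ionisation, and any product of retention would be a separable diastereomer, not an enantiomer.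

Step 6
Reactants: 7 (2R)-2-{(R)-[3,4-bis(benzyloxy)phenyl][3-(methoxymethoxy)-5-(triisopropylsilyloxy)phenoxy]methyl}oxirane
Product: 8 (2R,3R)-2-[3,4-bis(benzyloxy)phenyl]-5-(methoxymethoxy)-7-(triisopropylsilyloxy)chroman-3-ol (3′,4′-di-O-benzyl-5-O-MOM-7-O-TIPS-epicatechin)
Conditions: AuCl3 (5 mol %), AgOTf (15 mol %), 4 Å MS, ClCH2CH2Cl, 0 °C → rt
Reagents that add atoms: none
Why: The Lewis acid binds the oxirane oxygen, the A-ring carbon ortho to the ether oxygen and ortho to the MOM ether attacks the primary carbon C4 from the rear, and the Wheland intermediate passes its proton to the alkoxide, which forms C4–C4a and frees the 3-OH. This is the known Lewis-acid-catalysed intramolecular Friedel–Crafts (epoxy–arene) cyclisation of aryl glycidyl ethers to chroman-3-ols. The pyran ring closes in the 6-endo-tet mode, since the 5-exo alternative would require attack on the secondary oxirane carbon, which is hindered by the neighbouring C2 centre and deactivated by its C–O bond. No stereocentre is formed: the C3–O bond is not broken and C2 is not involved, so the threo (R,R) ether should give the 2,3-cis (2R,3R) flavan. The step needs attack by the ring carbon between O1 and the MOM ether and not by the one between O1 and the silyl ether; both are ortho/ortho/para to the three oxygens and so similar electronically, and the choice is left to the bulk of the triisopropylsilyl group, which screens its two neighbours. The three donor oxygens make the A ring nucleophilic enough for a weak acid, which is what should keep the p-alkoxybenzylic C2–O bond from ionising and the B ring from migrating.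

Step 7
Reactants: 8 (2R,3R)-2-[3,4-bis(benzyloxy)phenyl]-5-(methoxymethoxy)-7-(triisopropylsilyloxy)chroman-3-ol
Product: 9 (2R,3R)-2-[3,4-bis(benzyloxy)phenyl]-7-(triisopropylsilyloxy)chroman-3,5-diol
Conditions: conc. HCl (cat.), MeOH–THF, 40 °C
Reagents that add atoms: none
Why: Acid-catalysed acetal exchange with methanol (MOM cleavage) should free the 5-OH, while the aryl TIPS ether, the benzyl ethers and the cyclic benzylic ether are stable to dilute acid at this temperature.

Step 8
Reactants: 9 (2R,3R)-2-[3,4-bis(benzyloxy)phenyl]-7-(triisopropylsilyloxy)chroman-3,5-diol; 10 3,4,5-tris(benzyloxy)benzoic acid (3 equiv)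
Product: 11 (2R,3R)-2-[3,4-bis(benzyloxy)phenyl]-7-(triisopropylsilyloxy)chroman-3,5-diyl bis[3,4,5-tris(benzyloxy)benzoate]
Conditions: DCC, DMAP, CH2Cl2, rt
Reagents that add atoms: none
Why: Steglich esterification should acylate both the phenolic 5-OH and the axial secondary 3-OH with the protected gallic acid, the 7-oxygen being blocked as its silyl ether.

Step 9
Reactants: 11 (2R,3R)-2-[3,4-bis(benzyloxy)phenyl]-7-(triisopropylsilyloxy)chroman-3,5-diyl bis[3,4,5-tris(benzyloxy)benzoate]
Product: 12 (2R,3R)-2-[3,4-bis(benzyloxy)phenyl]-7-hydroxychroman-3,5-diyl bis[3,4,5-tris(benzyloxy)benzoate]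
Conditions: TBAF, AcOH (1:1), THF, 0 °C → rt
Reagents that add atoms: none
Why: Fluoride-induced cleavage of the aryl silyl ether; the acetic acid buffer keeps the liberated phenoxide protonated so that the phenyl gallate ester at O5 should be neither cleaved nor transferred.

Step 10
Reactants: 12 (2R,3R)-2-[3,4-bis(benzyloxy)phenyl]-7-hydroxychroman-3,5-diyl bis[3,4,5-tris(benzyloxy)benzoate]
Product: 13 (−)-epicatechin 3,5-di-O-gallate, (2R,3R)-2-(3,4-dihydroxyphenyl)-7-hydroxychroman-3,5-diyl bis(3,4,5-trihydroxybenzoate)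
Conditions: H2 (1 atm), 20% Pd(OH)2/C, THF–MeOH, rt
Reagents that add atoms: none
Why: Catalytic hydrogenolysis of the eight benzyl ethers under neutral conditions should leave the two gallate esters, the cyclic C2–O1 ether and both stereocentres untouched and give the target.

**Compound list**

1 | 3,4-bis(benzyloxy)benzaldehyde | O=Cc1ccc(OCc2ccccc2)c(OCc2ccccc2)c1 | starting material
2 | (±)-1-[3,4-bis(benzyloxy)phenyl]prop-2-en-1-ol | C=CC(O)c1ccc(OCc2ccccc2)c(OCc2ccccc2)c1 | intermediate
3 | (S)-[3,4-bis(benzyloxy)phenyl][(2R)-oxiran-2-yl]methanol | C1[C@@H](O1)[C@H](c1ccc(OCc2ccccc2)c(OCc2ccccc2)c1)O | intermediate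
4 | phloroglucinol (benzene-1,3,5-triol) | Oc1cc(O)cc(O)c1 | starting material
5 | 5-(triisopropylsilyloxy)benzene-1,3-diol | Oc1cc(O)cc(O[Si](C(C)C)(C(C)C)C(C)C)c1 | intermediate
6 | 3-(methoxymethoxy)-5-(triisopropylsilyloxy)phenol | COCOc1cc(O)cc(O[Si](C(C)C)(C(C)C)C(C)C)c1 | intermediate
7 | (2R)-2-{(R)-[3,4-bis(benzyloxy)phenyl][3-(methoxymethoxy)-5-(triisopropylsilyloxy)phenoxy]methyl}oxirane | C1[C@@H](O1)[C@@H](c1ccc(OCc2ccccc2)c(OCc2ccccc2)c1)Oc1cc(OCOC)cc(O[Si](C(C)C)(C(C)C)C(C)C)c1 | intermediate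
8 | (2R,3R)-2-[3,4-bis(benzyloxy)phenyl]-5-(methoxymethoxy)-7-(triisopropylsilyloxy)chroman-3-ol | COCOc1cc(O[Si](C(C)C)(C(C)C)C(C)C)cc2c1C[C@@H](O)[C@@H](c1ccc(OCc3ccccc3)c(OCc3ccccc3)c1)O2 | intermediate
9 | (2R,3R)-2-[3,4-bis(benzyloxy)phenyl]-7-(triisopropylsilyloxy)chroman-3,5-diol | Oc1cc(O[Si](C(C)C)(C(C)C)C(C)C)cc2c1C[C@@H](O)[C@@H](c1ccc(OCc3ccccc3)c(OCc3ccccc3)c1)O2 | intermediate
10 | 3,4,5-tris(benzyloxy)benzoic acid | OC(=O)c1cc(OCc2ccccc2)c(OCc2ccccc2)c(OCc2ccccc2)c1 | starting material
11 | (2R,3R)-2-[3,4-bis(benzyloxy)phenyl]-7-(triisopropylsilyloxy)chroman-3,5-diyl bis[3,4,5-tris(benzyloxy)benzoate] | O=C(Oc1cc(O[Si](C(C)C)(C(C)C)C(C)C)cc2c1C[C@@H](OC(=O)c3cc(OCc4ccccc4)c(OCc4ccccc4)c(OCc4ccccc4)c3)[C@@H](c3ccc(OCc4ccccc4)c(OCc4ccccc4)c3)O2)c1cc(OCc2ccccc2)c(OCc2ccccc2)c(OCc2ccccc2)c1 | intermediate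
12 | (2R,3R)-2-[3,4-bis(benzyloxy)phenyl]-7-hydroxychroman-3,5-diyl bis[3,4,5-tris(benzyloxy)benzoate] | O=C(Oc1cc(O)cc2c1C[C@@H](OC(=O)c3cc(OCc4ccccc4)c(OCc4ccccc4)c(OCc4ccccc4)c3)[C@@H](c3ccc(OCc4ccccc4)c(OCc4ccccc4)c3)O2)c1cc(OCc2ccccc2)c(OCc2ccccc2)c(OCc2ccccc2)c1 | intermediate
13 | (−)-epicatechin 3,5-di-O-gallate | O=C(Oc1cc(O)cc2c1C[C@@H](OC(=O)c1cc(O)c(O)c(O)c1)[C@@H](c1ccc(O)c(O)c1)O2)c1cc(O)c(O)c(O)c1 | target

**Step count**

Total: 10 steps. Longest linear sequence: 8 steps (1 → 13 through steps 1, 2, 5–10; the phloroglucinol branch through steps 3, 4, 5–10 is equally long).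

**Steps most likely to fail**

Step 6 (key step). The ring may close in part through the ortho carbon next to the silyl ether (regiochemical leakage), because the two ortho carbons differ only in their steric surroundings. The fallback sets out from 7 and comes back at 12; it makes either regiochemical outcome usable by reversing the order in which the two orthogonal phenol protecting groups are removed. The cyclisation is run as in step 6 and the isomer (2R,3R)-2-[3,4-bis(benzyloxy)phenyl]-7-(methoxymethoxy)-5-(triisopropylsilyloxy)chroman-3-ol F1 is separated. TBAF/AcOH in THF would free its 5-OH to give (2R,3R)-2-[3,4-bis(benzyloxy)phenyl]-7-(methoxymethoxy)chroman-3,5-diol F2. DCC/DMAP with 10 would give the 7-O-MOM 3,5-digallate F3. ZnBr2/n-PrSH in CH2Cl2 at 0 °C would then remove the MOM ether without touching the esters and give 12.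

Step 5. The oxyphosphonium intermediate may ionise at the p-alkoxybenzylic carbon, which would cause loss of inversion and C-alkylation of the electron-rich phenol. The fallback sets out from 1 and 6 and comes back at 7; it makes the C2–O bond by titanium-templated opening of a cis-2,3-epoxy alcohol instead of by displacement at a carbinol.
- Z-selective Horner–Wadsworth–Emmons olefination of 1 with ethyl bis(2-methylphenoxy)phosphorylacetate (NaH, THF, −78 °C) would give ethyl (Z)-3-[3,4-bis(benzyloxy)phenyl]prop-2-enoate F4.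
- DIBAL-H would give (Z)-3-[3,4-bis(benzyloxy)phenyl]prop-2-en-1-ol F5.
- Sharpless epoxidation with D-(−)-DIPT would give [(2R,3S)-3-[3,4-bis(benzyloxy)phenyl]oxiran-2-yl]methanol F6.
- Ti(OiPr)4 with phenol 6 in toluene should deliver the phenoxide to the benzylic C3 with inversion and give (2R,3R)-3-[3,4-bis(benzyloxy)phenyl]-3-[3-(methoxymethoxy)-5-(triisopropylsilyloxy)phenoxy]propane-1,2-diol F7.
- Selective sulfonylation of the primary hydroxyl (TsCl, Et3N, cat. Bu2SnO) would give the tosylate (2R,3R)-3-[3,4-bis(benzyloxy)phenyl]-2-hydroxy-3-[3-(methoxymethoxy)-5-(triisopropylsilyloxy)phenoxy]propyl 4-methylbenzenesulfonate F8, and NaH in THF would close the terminal oxirane 7.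

Step 2. The titanium catalyst may ionise or transpose the electron-rich 1-arylallyl alcohol, and oxygen transfer to the unsubstituted vinyl group is slow, so yield and selectivity may erode. The fallback does not branch from a numbered compound: it replaces 1 and 2 by purchased methyl (R)-glycidate and 4-bromo-1,2-bis(benzyloxy)benzene and comes back at 3. It takes the oxirane stereocentre from the chiral pool and sets the carbinol by chelation-controlled reduction.
- Methyl (R)-glycidate with MeNH(OMe)·HCl and i-PrMgCl (THF, −20 °C) would give the Weinreb amide (R)-N-methoxy-N-methyloxirane-2-carboxamide F9.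
- The aryllithium from 4-bromo-1,2-bis(benzyloxy)benzene (n-BuLi, THF, −78 °C) would add to F9 to give (R)-[3,4-bis(benzyloxy)phenyl](oxiran-2-yl)methanone F10.
- Zn(BH4)2 in Et2O at −20 °C should reduce the zinc-chelated epoxy ketone from its open face to the erythro alcohol 3.

**Further compounds**

F1 | step 6 | (2R,3R)-2-[3,4-bis(benzyloxy)phenyl]-7-(methoxymethoxy)-5-(triisopropylsilyloxy)chroman-3-ol | CC(C)[Si](C(C)C)(C(C)C)Oc1cc(OCOC)cc2c1C[C@@H](O)[C@@H](c1ccc(OCc3ccccc3)c(OCc3ccccc3)c1)O2
F2 | step 6 | (2R,3R)-2-[3,4-bis(benzyloxy)phenyl]-7-(methoxymethoxy)chroman-3,5-diol | Oc1cc(OCOC)cc2c1C[C@@H](O)[C@@H](c1ccc(OCc3ccccc3)c(OCc3ccccc3)c1)O2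
F3 | step 6 | (2R,3R)-2-[3,4-bis(benzyloxy)phenyl]-7-(methoxymethoxy)chroman-3,5-diyl bis[3,4,5-tris(benzyloxy)benzoate] | O=C(Oc1cc(OCOC)cc2c1C[C@@H](OC(=O)c3cc(OCc4ccccc4)c(OCc4ccccc4)c(OCc4ccccc4)c3)[C@@H](c3ccc(OCc4ccccc4)c(OCc4ccccc4)c3)O2)c1cc(OCc2ccccc2)c(OCc2ccccc2)c(OCc2ccccc2)c1
F4 | step 5 | ethyl (Z)-3-[3,4-bis(benzyloxy)phenyl]prop-2-enoate | CCOC(=O)/C=C\c1ccc(OCc2ccccc2)c(OCc2ccccc2)c1
F5 | step 5 | (Z)-3-[3,4-bis(benzyloxy)phenyl]prop-2-en-1-ol | OC/C=C\c1ccc(OCc2ccccc2)c(OCc2ccccc2)c1
F6 | step 5 | [(2R,3S)-3-[3,4-bis(benzyloxy)phenyl]oxiran-2-yl]methanol | OC[C@H]1O[C@H]1c1ccc(OCc2ccccc2)c(OCc2ccccc2)c1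
F7 | step 5 | (2R,3R)-3-[3,4-bis(benzyloxy)phenyl]-3-[3-(methoxymethoxy)-5-(triisopropylsilyloxy)phenoxy]propane-1,2-diol | OC[C@@H](O)[C@@H](c1ccc(OCc2ccccc2)c(OCc2ccccc2)c1)Oc1cc(OCOC)cc(O[Si](C(C)C)(C(C)C)C(C)C)c1
F8 | step 5 | (2R,3R)-3-[3,4-bis(benzyloxy)phenyl]-2-hydroxy-3-[3-(methoxymethoxy)-5-(triisopropylsilyloxy)phenoxy]propyl 4-methylbenzenesulfonate | Cc1ccc(cc1)S(=O)(=O)OC[C@@H](O)[C@@H](c1ccc(OCc2ccccc2)c(OCc2ccccc2)c1)Oc1cc(OCOC)cc(O[Si](C(C)C)(C(C)C)C(C)C)c1
F9 | step 2 | (R)-N-methoxy-N-methyloxirane-2-carboxamide | CON(C)C(=O)[C@H]1CO1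
F10 | step 2 | (R)-[3,4-bis(benzyloxy)phenyl](oxiran-2-yl)methanone | O=C(c1ccc(OCc2ccccc2)c(OCc2ccccc2)c1)[C@H]1CO1
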